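**Plan**

- Retrosynthesis: the C12–C13 bond of ring C is cut first, to an acylium ion at C-12 and an allylsilane C13=C16–CH2SiMe3 held in a spiro ring D. Then come C2–C3 (ring A, dialdehyde pinacol), C4–C5 with the lactone C–O bond (tethered Michael), C1–C10, C6–C7, C13=C16 (metathesis), and C8–C15 with C9–C11 (conjugate addition–alkylation), back to a 4-silyloxycyclopentenone that is ring B.
- Forward: ring B is bought. C-9 and the quaternary spiro carbon C-8 are set on it, ring D is closed by metathesis, C-7 is added by carbonylation, the C-10 carbinol and the lactone follow, ring A is closed by pinacol coupling, and ring C is closed last.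
- Enabling feature: C-13 is the bridgehead of the bicyclo[3.2.1]octane (rings C and D) and sits between the C-12 carbonyl and the C-16 exocyclic methylene. This β,γ-unsaturated ketone cannot conjugate, so it is an acylated 2-substituted allyl unit C12–C13–C16=C17.
- Stereochemistry: the single stereocentre of (R)-4-silyloxycyclopentenone steers C-9 (trans addition), C-8 (alkylation trans to C-9) and C-10 (addition trans to C-9). The cis-fused lactone fixes C-5 and C-4, samarium chelation under the lactone bridge gives the 2β,3β-diol, the bridged ring fixes C-13, and C-6 is equilibrated late.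

Key step: step 18

Remark: locants follow the gibberellane numbering of the target in all intermediates; α is the face of ring B that carries the lactone oxygen at C-10 and β the opposite face; the 6β-carboxyl is taken to be the thermodynamically preferred C-6 epimer.

Step 1
Reactants: 1 (R)-4-[(tert-butyldimethylsilyl)oxy]cyclopent-2-en-1-one
Product: 2 (R)-4-[(tert-butyldimethylsilyl)oxy]-2-iodocyclopent-2-en-1-one
Conditions: I2, pyridine, CH2Cl2, 0 °C to rt
Reagents that add atoms: iodine, II
Why: α-Iodination of the enone by pyridine conjugate addition, iodination of the enolate and elimination (addition–elimination) should leave the silyloxy stereocentre untouched and create no new one.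

Step 2
Reactants: 2 (R)-4-[(tert-butyldimethylsilyl)oxy]-2-iodocyclopent-2-en-1-one
Product: 3 (R)-2-allyl-4-[(tert-butyldimethylsilyl)oxy]cyclopent-2-en-1-one
Conditions: allylSnBu3, Pd(PPh3)4 (5 mol %), CuI (10 mol %), DMF, rt
Reagents that add atoms: allyltributylstannane, C=CC[Sn](CCCC)(CCCC)CCCC
Why: Stille coupling of the α-iodoenone (oxidative addition, copper-assisted transmetalation, reductive elimination) should put the future C-14 arm on C-8 under conditions mild enough to keep the allyl double bond out of conjugation.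

Step 3
Reactants: 4 [2-(chloromethyl)prop-2-en-1-yl]trimethylsilane
Product: 5 [2-(iodomethyl)prop-2-en-1-yl]trimethylsilane
Conditions: NaI, acetone, rt, dark
Reagents that add atoms: sodium iodide, [Na+].[I-]
Why: Finkelstein exchange driven by precipitation of NaCl should give the allylic iodide needed for a fast enolate alkylation.

Step 4
Reactants: 3 (R)-2-allyl-4-[(tert-butyldimethylsilyl)oxy]cyclopent-2-en-1-one; 5 [2-(iodomethyl)prop-2-en-1-yl]trimethylsilane
Product: 7 (2R,3R,4R)-2-allyl-4-[(tert-butyldimethylsilyl)oxy]-3-(1,3-dioxolan-2-ylmethyl)-2-{2-[(trimethylsilyl)methyl]prop-2-en-1-yl}cyclopentan-1-one, via trimethylsilyl enol ether 6 (not isolated)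
Conditions: (1,3-dioxolan-2-ylmethyl)MgBr, CuBr·SMe2 (10 mol %), Me3SiCl, THF, −78 °C; concentrate; MeLi, THF, 0 °C; then 5, HMPA, −78 to −30 °C
Reagents that add atoms: (1,3-dioxolan-2-ylmethyl)magnesium bromide, Br[Mg]CC1OCCO1; compound 5, C=C(CI)C[Si](C)(C)C; chlorotrimethylsilane, C[Si](C)(C)Cl (silicon carried only in 6)
Why: Copper-catalysed conjugate addition trans to the silyloxy group sets C-9, silylation fixes the enolate regiochemistry, and the lithium enolate freed by MeLi should be alkylated trans to the new C-9 side chain, so that the allyl arm (C-14) ends cis and the silylmethylallyl arm (C-15) trans to C-11 at quaternary C-8 (three-component conjugate addition–enolate alkylation).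

Step 5
Reactants: 7 (2R,3R,4R)-2-allyl-4-[(tert-butyldimethylsilyl)oxy]-3-(1,3-dioxolan-2-ylmethyl)-2-{2-[(trimethylsilyl)methyl]prop-2-en-1-yl}cyclopentan-1-one
Product: 8 spiro ketone 3-[(tert-butyldimethylsilyl)oxy]-4-(1,3-dioxolan-2-ylmethyl)-7-[(trimethylsilyl)methyl]spiro[4.4]non-7-en-1-one (ring B ketone at C-6, ring D allylsilane, C-14 arm α)
Conditions: second-generation Grubbs catalyst RuCl2(=CHPh)(PCy3)(H2IMes) (5 mol %), CH2Cl2, 40 °C
Reagents that add atoms: none
Why: Ring-closing metathesis of the two geminal allyl arms should close the five-membered ring D as a trisubstituted allylsilane olefin C13=C16, with C-8 remaining stereogenic because the silylmethyl group marks the β arm.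

Step 6
Reactants: 8 spiro ketone
Product: 9 enol triflate of 8 (C-6 OTf, C5=C6)
Conditions: KN(SiMe3)2, THF, −78 °C; PhNTf2, −78 to −20 °C
Reagents that add atoms: N-phenylbis(trifluoromethanesulfonimide), O=S(=O)(N(c1ccccc1)S(=O)(=O)C(F)(F)F)C(F)(F)F
Why: Enolisation can occur only toward C-5 because C-8 is quaternary, and O-triflation of the potassium enolate at −78 °C should outrun β-elimination of the C-10 silyloxy group (enol triflate formation).

Step 7
Reactants: 9 enol triflate
Product: 10 2-(trimethylsilyl)ethyl enoate (C-7 ester on C-6, C5=C6, 10β-OTBS)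
Conditions: Pd(OAc)2 (5 mol %), dppp, CO (1 atm), Me3SiCH2CH2OH, Et3N, DMF, 60 °C
Reagents that add atoms: carbon monoxide, [C-]#[O+]; 2-(trimethylsilyl)ethan-1-ol, C[Si](C)(C)CCO
Why: Palladium-catalysed alkoxycarbonylation of the vinyl triflate should install C-7 as a fluoride-labile ester without touching the allylsilane or the acetal.

Step 8
Reactants: 10 2-(trimethylsilyl)ethyl enoate
Product: 11 allylic alcohol (10β-OH)
Conditions: HF·pyridine, pyridine, THF, 0 °C to rt
Reagents that add atoms: none
Why: Buffered HF should cleave the secondary allylic silyl ether selectively, since the carbon-bound silicon of the allylsilane and of the ester is far less prone to fluoride attack (desilylation).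

Step 9
Reactants: 11 allylic alcohol
Product: 12 enone (C-10 ketone conjugated to the C5=C6 enoate)
Conditions: DMP (1,1,1-triacetoxy-1,1-dihydro-1,2-benziodoxol-3(1H)-one), CH2Cl2, 0 °C to rt
Reagents that add atoms: none
Why: Hypervalent-iodine oxidation under near-neutral conditions should give the ketone without epimerising the adjacent C-9 stereocentre.

Step 10
Reactants: 13 2,2,5-trimethyl-1,3-dioxane-4,6-dione
Product: 14 3-(ethylsulfanyl)-2-methyl-3-oxopropanoic acid
Conditions: EtSH (excess), toluene, sealed tube, 90 °C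
Reagents that add atoms: ethanethiol, CCS
Why: Thermal opening of the dioxanedione by the thiol with loss of acetone (acyl transfer through the acylketene) should give the malonic half thioester.

Step 11
Reactants: 14 3-(ethylsulfanyl)-2-methyl-3-oxopropanoic acid
Product: 15 S-ethyl 3-chloro-2-methyl-3-oxopropanethioate
Conditions: (COCl)2, DMF (cat.), CH2Cl2, 0 °C to rt, used crude
Reagents that add atoms: oxalyl chloride, ClC(=O)C(=O)Cl
Why: Acid chloride formation through the chloroiminium catalyst should activate the acid for acylation of a hindered alkoxide.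

Step 12
Reactants: 12 enone; 15 S-ethyl 3-chloro-2-methyl-3-oxopropanethioate
Product: 17 tertiary C-10 ester of 2-methylthiomalonate bearing 10β-CH2C(O)SEt, via lithium alkoxide 16 (not isolated)
Conditions: EtSC(O)CH3, LiN(SiMe3)2, THF, −78 °C; add 12; then 15, −78 to −20 °C
Reagents that add atoms: S-ethyl ethanethioate, CCSC(C)=O; compound 15, CCSC(=O)C(C)C(Cl)=O; lithium bis(trimethylsilyl)amide, [Li+].C[Si](C)(C)[N-][Si](C)(C)C (lithium carried only in 16)
Why: Aldol-type 1,2-addition of the lithium thioester enolate to the C-10 ketone from the β face, trans to the adjacent C-9 side chain, should set the C-10 carbinol with oxygen α, and O-acylation at low temperature traps the aldolate before retro-aldol.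

Step 13
Reactants: 17 tertiary thiomalonate ester
Product: 18 cis-fused 19,10-lactone with C-4 methyl and C(O)SEt, 5β-H and 6α-ester
Conditions: Cs2CO3 (0.5 equiv), MeCN, 0 °C
Reagents that add atoms: none
Why: Intramolecular Michael addition of the thiomalonate carbanion to C-5 (5-exo-trig, reacting through the thioester enolate that is exocyclic to the forming ring) should give the lactone, which can only be cis-fused at C-5; the planar thioester enolate arm should take the exo side at C-4 and leave methyl endo, and kinetic protonation of the ester enolate on the convex β face gives the 6α-ester that is corrected in step 19.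

Step 14
Reactants: 18 lactone bis-thioester
Product: 19 dialdehyde (C-2 and C-3 formyl groups)
Conditions: Et3SiH, Pd/C (10 wt %), acetone, rt
Reagents that add atoms: none
Why: Fukuyama reduction should convert both thioesters into aldehydes under neutral conditions that spare the esters, the lactone, the acetal, the trisubstituted allylsilane and the base-sensitive β-acyloxy aldehyde.

Step 15
Reactants: 19 dialdehyde
Product: 20 2β,3β-diol (ring A closed)
Conditions: SmI2 (2.5 equiv), t-BuOH, THF, −78 °C
Reagents that add atoms: none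
Why: Pinacol coupling through a samarium-bridged bis-ketyl should close the six-membered ring A as a cis-diol, and only the β,β arrangement is open because a 2α-oxygen would point into the lactone bridge.

Step 16
Reactants: 20 2β,3β-diol
Product: 22 2β,3β-bis(triethylsilyloxy) aldehyde (C-12 formyl), via bis(triethylsilyl) ether acetal 21 (not isolated)
Conditions: Et3SiOTf (4 equiv), 2,4,6-collidine, CH2Cl2, −40 to 0 °C; then H2O
Reagents that add atoms: triethylsilyl trifluoromethanesulfonate, CC[Si](CC)(CC)OS(=O)(=O)C(F)(F)F; water, O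
Why: The silyl triflate should silylate both hydroxyls and then open the aldehyde acetal to a collidinium adduct that water hydrolyses to the aldehyde (chemoselective silyl-triflate acetal cleavage), with no stereocentre involved.

Step 17
Reactants: 22 bis(triethylsilyloxy) aldehyde
Product: 23 carboxylic acid (C-12 CO2H)
Conditions: NaClO2, NaH2PO4, 2-methyl-2-butene, t-BuOH/H2O, 0 °C
Reagents that add atoms: sodium chlorite, [Na+].[O-]Cl=O
Why: Pinnick oxidation with a large excess of the alkene scavenger should take the aldehyde to the acid while hypochlorous acid is kept away from the allylsilane.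

Step 18
Reactants: 23 carboxylic acid
Product: 25 tetracyclic 12-ketone with C-16 exocyclic methylene (6α-ester), via acid chloride 24 (not isolated)
Conditions: 1-chloro-N,N,2-trimethylprop-1-en-1-amine, CH2Cl2, 0 °C; then SnCl4 (1.2 equiv), 2,6-di-tert-butylpyridine, CH2Cl2, −78 °C
Reagents that add atoms: 1-chloro-N,N,2-trimethylprop-1-en-1-amine, CC(C)=C(Cl)N(C)C (chlorine carried only in 24)
Why: The acid is converted under neutral conditions into acid chloride 24, which SnCl4 ionises to an acylium ion that is attacked by the γ-carbon C-13 of the allylsilane; the β-silyl cation at C-16 then loses Me3SiCl, so that the double bond moves out to C16=C17 (SE2′ acylation). The closest known reaction type is the Lewis-acid acylation of allylsilanes by acid chlorides, run here intramolecularly as an acylative Hosomi–Sakurai-type cyclisation. Ring C, the only ring closed, forms in a 6-exo-trig mode (C-12 bonds to the nearer olefinic carbon and C-16 stays outside the new ring) and completes the bicyclo[3.2.1]octane. The new stereocentre C-13 is substrate-controlled: the C-11 tether on the α face of ring B can reach only the α arm of the spiro ring (C-14 and C-13), so its configuration follows from C-8 and C-9. The step needs attack at C-13 and not C-16 and an exocyclic and not an endocyclic olefin, both secured by silicon (γ-attack, β-cation, loss of the silyl group), and the product cannot isomerise to a conjugated enone because C-13 is a bridgehead. Protodesilylation should be suppressed by the hindered pyridine base and the low temperature.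

Step 19
Reactants: 25 tetracyclic ketone (6α-ester)
Product: 26 tetracyclic ketone (6β-ester, natural C-6)
Conditions: t-BuOK (0.3 equiv), t-BuOH/THF, 0 °C to rt
Reagents that add atoms: none
Why: Base-mediated equilibration through the ester enolate should move the C-7 ester to the convex β face trans to C-4, the thermodynamically preferred configuration, while C-4 is now locked by ring A and C-13 cannot enolise (epimerisation).

Step 20
Reactants: 26 tetracyclic ketone (6β-ester)
Product: 27 target, 2β,3β-dihydroxy-12-oxo C19-gibberellin 19,10-lactone 7-acid (CNP0307952.1)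
Conditions: Bu4NF, AcOH (1:1), THF, 0 °C to rt
Reagents that add atoms: none
Why: Fluoride should remove both triethylsilyl ethers and fragment the 2-(trimethylsilyl)ethyl ester in one operation, and the acetic acid buffer should prevent retro-aldol opening at C3–C4 (fluoride desilylation).

**Compound list**

1 | (R)-4-[(tert-butyldimethylsilyl)oxy]cyclopent-2-en-1-one | O=C1C=C[C@H](O[Si](C)(C)C(C)(C)C)C1 | starting material
2 | (R)-4-[(tert-butyldimethylsilyl)oxy]-2-iodocyclopent-2-en-1-one | O=C1C(I)=C[C@H](O[Si](C)(C)C(C)(C)C)C1 | intermediate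
3 | (R)-2-allyl-4-[(tert-butyldimethylsilyl)oxy]cyclopent-2-en-1-one | O=C1C(CC=C)=C[C@H](O[Si](C)(C)C(C)(C)C)C1 | intermediate
4 | [2-(chloromethyl)prop-2-en-1-yl]trimethylsilane | C=C(CCl)C[Si](C)(C)C | starting material
5 | [2-(iodomethyl)prop-2-en-1-yl]trimethylsilane | C=C(CI)C[Si](C)(C)C | intermediate
6 | trimethylsilyl enol ether of the conjugate adduct: 2-allyl-3-(1,3-dioxolan-2-ylmethyl)-4-(TBSO)cyclopent-1-enyl trimethylsilyl ether, side chain trans to OTBS (not isolated) | [C@@H]1(O[Si](C)(C)C(C)(C)C)CC(O[Si](C)(C)C)=C(CC=C)[C@H]1CC2OCCO2 | intermediate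
7 | (2R,3R,4R)-2-allyl-4-[(tert-butyldimethylsilyl)oxy]-3-(1,3-dioxolan-2-ylmethyl)-2-{2-[(trimethylsilyl)methyl]prop-2-en-1-yl}cyclopentan-1-one | [C@@H]1(O[Si](C)(C)C(C)(C)C)CC(=O)[C@](CC=C)(CC(=C)C[Si](C)(C)C)[C@H]1CC2OCCO2 | intermediate
8 | 3-[(tert-butyldimethylsilyl)oxy]-4-(1,3-dioxolan-2-ylmethyl)-7-[(trimethylsilyl)methyl]spiro[4.4]non-7-en-1-one; C-9 side chain α, trans to 10β-OTBS, C-14 arm α, C-15 arm β | [C@@H]1(O[Si](C)(C)C(C)(C)C)CC(=O)[C@]2(CC(C[Si](C)(C)C)=CC2)[C@H]1CC3OCCO3 | intermediate
9 | enol triflate of 8 (C-6 triflate, C5=C6) | [C@@H]1(O[Si](C)(C)C(C)(C)C)C=C(OS(=O)(=O)C(F)(F)F)[C@]2(CC(C[Si](C)(C)C)=CC2)[C@H]1CC3OCCO3 | intermediate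
10 | 2-(trimethylsilyl)ethyl spiro[4.4]nona-1,7-diene-1-carboxylate bearing 3β-OTBS, 4α-(1,3-dioxolan-2-ylmethyl) and 7-CH2SiMe3 (C-7 ester on C-6) | [C@@H]1(O[Si](C)(C)C(C)(C)C)C=C(C(=O)OCC[Si](C)(C)C)[C@]2(CC(C[Si](C)(C)C)=CC2)[C@H]1CC3OCCO3 | intermediate
11 | allylic alcohol from 10 (10β-OH) | [C@@H]1(O)C=C(C(=O)OCC[Si](C)(C)C)[C@]2(CC(C[Si](C)(C)C)=CC2)[C@H]1CC3OCCO3 | intermediate
12 | enone: C-10 ketone conjugated to the C5=C6 2-(trimethylsilyl)ethyl enoate, 9α-(1,3-dioxolan-2-ylmethyl), spiro ring D allylsilane | O=C1C=C(C(=O)OCC[Si](C)(C)C)[C@]2(CC(C[Si](C)(C)C)=CC2)[C@H]1CC3OCCO3 | intermediate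
13 | 2,2,5-trimethyl-1,3-dioxane-4,6-dione | CC1C(=O)OC(C)(C)OC1=O | starting material
14 | 3-(ethylsulfanyl)-2-methyl-3-oxopropanoic acid | CCSC(=O)C(C)C(=O)O | intermediate
15 | S-ethyl 3-chloro-2-methyl-3-oxopropanethioate | CCSC(=O)C(C)C(Cl)=O | intermediate
16 | lithium alkoxide of the C-10 aldol adduct (10α-O−, 10β-CH2C(O)SEt) (not isolated) | [Li+].[O-][C@@]1(CC(=O)SCC)C=C(C(=O)OCC[Si](C)(C)C)[C@]2(CC(C[Si](C)(C)C)=CC2)[C@H]1CC3OCCO3 | intermediate
17 | tertiary 10α-ester of 3-(ethylsulfanyl)-2-methyl-3-oxopropanoic acid with 10β-CH2C(O)SEt (C-4 epimers) | [C@]1(OC(=O)C(C)C(=O)SCC)(CC(=O)SCC)C=C(C(=O)OCC[Si](C)(C)C)[C@]2(CC(C[Si](C)(C)C)=CC2)[C@H]1CC3OCCO3 | intermediate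
18 | cis-fused 19,10-lactone: C-4 methyl (endo) and C(O)SEt (exo), 5β-H, 6α-CO2CH2CH2SiMe3, 10β-CH2C(O)SEt | [C@]12(CC(=O)SCC)OC(=O)[C@](C)(C(=O)SCC)[C@H]1[C@@H](C(=O)OCC[Si](C)(C)C)[C@]3(CC(C[Si](C)(C)C)=CC3)[C@H]2CC4OCCO4 | intermediate
19 | dialdehyde: C-4 formyl (C-3) and 10β-CH2CHO (C-2) on lactone 18 | [C@]12(CC=O)OC(=O)[C@](C)(C=O)[C@H]1[C@@H](C(=O)OCC[Si](C)(C)C)[C@]3(CC(C[Si](C)(C)C)=CC3)[C@H]2CC4OCCO4 | intermediate
20 | 2β,3β-diol with rings A, B and D and the 19,10-lactone; 6α-ester, 9α-(1,3-dioxolan-2-ylmethyl), ring D allylsilane | [C@@]123C[C@H](O)[C@H](O)[C@@](C)(C(=O)O1)[C@H]2[C@@H](C(=O)OCC[Si](C)(C)C)[C@]4(CC(C[Si](C)(C)C)=CC4)[C@H]3CC5OCCO5 | intermediate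
21 | 2β,3β-bis(triethylsilyl) ether of 20 with the dioxolane intact (not isolated) | [C@@]123C[C@H](O[Si](CC)(CC)CC)[C@H](O[Si](CC)(CC)CC)[C@@](C)(C(=O)O1)[C@H]2[C@@H](C(=O)OCC[Si](C)(C)C)[C@]4(CC(C[Si](C)(C)C)=CC4)[C@H]3CC5OCCO5 | intermediate
22 | 2β,3β-bis(triethylsilyloxy) aldehyde (9α-CH2CHO) | [C@@]123C[C@H](O[Si](CC)(CC)CC)[C@H](O[Si](CC)(CC)CC)[C@@](C)(C(=O)O1)[C@H]2[C@@H](C(=O)OCC[Si](C)(C)C)[C@]4(CC(C[Si](C)(C)C)=CC4)[C@H]3CC=O | intermediate
23 | 2β,3β-bis(triethylsilyloxy) acid (9α-CH2CO2H) | [C@@]123C[C@H](O[Si](CC)(CC)CC)[C@H](O[Si](CC)(CC)CC)[C@@](C)(C(=O)O1)[C@H]2[C@@H](C(=O)OCC[Si](C)(C)C)[C@]4(CC(C[Si](C)(C)C)=CC4)[C@H]3CC(=O)O | intermediate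
24 | acid chloride of 23 (not isolated) | [C@@]123C[C@H](O[Si](CC)(CC)CC)[C@H](O[Si](CC)(CC)CC)[C@@](C)(C(=O)O1)[C@H]2[C@@H](C(=O)OCC[Si](C)(C)C)[C@]4(CC(C[Si](C)(C)C)=CC4)[C@H]3CC(=O)Cl | intermediate
25 | 2-(trimethylsilyl)ethyl ester of the 2β,3β-bis(triethylsilyl) ether of the 6-epi target: 12-ketone, 16-methylene, 6α-ester | C=C1C[C@]23C[C@H]1C(=O)C[C@H]2[C@@]12C[C@H](O[Si](CC)(CC)CC)[C@H](O[Si](CC)(CC)CC)[C@@](C)(C(=O)O1)[C@H]2[C@H]3C(=O)OCC[Si](C)(C)C | intermediate
26 | 2-(trimethylsilyl)ethyl ester of the 2β,3β-bis(triethylsilyl) ether of the target (6β-ester) | C=C1C[C@]23C[C@H]1C(=O)C[C@H]2[C@@]12C[C@H](O[Si](CC)(CC)CC)[C@H](O[Si](CC)(CC)CC)[C@@](C)(C(=O)O1)[C@H]2[C@@H]3C(=O)OCC[Si](C)(C)C | intermediate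
27 | CNP0307952.1, 2β,3β-dihydroxy-12-oxo-20-norgibberell-16-ene-7,19-dioic acid 19,10-lactone | C=C1C[C@]23C[C@H]1C(=O)C[C@H]2[C@@]12C[C@H](O)[C@H](O)[C@@](C)(C(=O)O1)[C@H]2[C@@H]3C(=O)O | target

**Step count and risks**

Total steps: 20. Longest linear sequence: 17 steps (steps 1, 2, 4 to 9 and 12 to 20); steps 3, 10 and 11 make the two side reagents.

Steps most likely to fail:

Step 13. The Michael closure may show poor facial discrimination at C-4, so that the thioester ends on the endo face and ring A cannot close later. Acyl transfer from the side-chain thioester to the malonate carbanion may also compete. The fallback sets out from 12 and fixes C-4 by approach of an electrophile instead of by a ring-closing transition state. Addition of (Z)-2-ethoxyvinyllithium (from tributyl[(Z)-2-ethoxyvinyl]stannane and BuLi) to the C-10 ketone and trapping of the alkoxide with 2-bromopropanoyl bromide should give the 2-bromopropanoate of the 10β-(2-ethoxyvinyl) carbinol F1. A Bu3SnH/AIBN 5-exo-trig radical cyclisation onto the enoate should close the cis-fused lactone with hydrogen and methyl at C-4, F2. Deprotonation with LiN(SiMe3)2 and C-formylation with 2,2,2-trifluoroethyl formate on the exo face should give the 4-formyl-4-methyl lactone F3. Brief oxalic acid hydrolysis of the enol ether comes back to the route at dialdehyde 19.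

Step 4. C-alkylation of the fully substituted enolate may be slow, which would allow proton transfer to the C-5 enolate and β-elimination of the silyloxy group. The fallback sets out from 3 through the same silyl enol ether 6 and uses a smaller, more reactive electrophile, with the silicon brought in afterwards. The lithium enolate is alkylated with 2,3-dibromopropene to give the 2-bromoallyl ketone F4. A Negishi coupling of the vinyl bromide with Me3SiCH2ZnCl and Pd(PPh3)4 then comes back to the route at 7.

Step 18. The allylsilane may be protodesilylated, or the silyl ethers lost to the Lewis acid, before the acylium ion is captured. The fallback sets out from aldehyde 22 and leaves out the oxidation to the acid. A BF3·OEt2-mediated intramolecular Hosomi–Sakurai allylation at −78 °C should close ring C to the 12-hydroxy-16-methylene compound F5 by the same γ-attack. Oxidation of the C-12 alcohol with the periodinane of step 9 comes back to the route at 25.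

Further compounds
F1 | step 13 | 2-bromopropanoate of the 10β-[(Z)-2-ethoxyvinyl] tertiary carbinol derived from 12 | [C@]1(OC(=O)C(C)Br)(/C=C\OCC)C=C(C(=O)OCC[Si](C)(C)C)[C@]2(CC(C[Si](C)(C)C)=CC2)[C@H]1CC3OCCO3
F2 | step 13 | cis-fused 19,10-lactone with hydrogen and methyl at C-4, 10β-[(Z)-2-ethoxyvinyl] and 6α-ester | [C@]12(/C=C\OCC)OC(=O)C(C)[C@H]1[C@@H](C(=O)OCC[Si](C)(C)C)[C@]3(CC(C[Si](C)(C)C)=CC3)[C@H]2CC4OCCO4
F3 | step 13 | 4-formyl-4-methyl lactone (formyl exo) with 10β-[(Z)-2-ethoxyvinyl] | [C@]12(/C=C\OCC)OC(=O)[C@](C)(C=O)[C@H]1[C@@H](C(=O)OCC[Si](C)(C)C)[C@]3(CC(C[Si](C)(C)C)=CC3)[C@H]2CC4OCCO4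
F4 | step 4 | 2-allyl-2-(2-bromoprop-2-en-1-yl)-4-[(tert-butyldimethylsilyl)oxy]-3-(1,3-dioxolan-2-ylmethyl)cyclopentan-1-one, bromoallyl group trans to the C-3 side chain | [C@@H]1(O[Si](C)(C)C(C)(C)C)CC(=O)[C@](CC=C)(CC(Br)=C)[C@H]1CC2OCCO2
F5 | step 18 | 12-hydroxy-16-methylene tetracycle, 2β,3β-bis(triethylsilyl) ether, 6α-2-(trimethylsilyl)ethyl ester (C-12 epimers) | C=C1C[C@]23C[C@H]1C(O)C[C@H]2[C@@]12C[C@H](O[Si](CC)(CC)CC)[C@H](O[Si](CC)(CC)CC)[C@@](C)(C(=O)O1)[C@H]2[C@H]3C(=O)OCC[Si](C)(C)C
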